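Which form holds the catalyst when 20% of the substrate is converted, and how strongly do partner and free catalyst then move the rate of making target?

substrate 0.99 M; partner 1.29 M; free catalyst 20 mM

    open intermediate → side product (k1 = 0.00426 s⁻¹)
    partner + catalyst intermediate → free catalyst + target (k2 = 0.0291 M⁻¹ s⁻¹)
    free catalyst + open intermediate ⇌ catalyst intermediate (K3 = 2.3 M⁻¹, k3 = 0.107 M⁻¹ s⁻¹)
    substrate + free catalyst ⇌ free catalyst + open intermediate (K4 = 1.2, k4 = 0.0484 M⁻¹ s⁻¹)

- the form that holds most of the catalyst when 20% of the substrate are converted (catalyst intermediate / free catalyst)
- its share of the catalyst then
- apparent order in partner when 20% of the substrate are converted (percent change of the rate of making target for one percent more partner charged)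
- apparent order in free catalyst when 20% of the substrate are converted (percent change of the rate of making target for one percent more free catalyst charged)
- factor on the rate of making target when 20% of the substrate are converted if free catalyst is charged twice over

Write the balance of the catalyst, the reagent you charged least of, in fractions of its charge. Free fraction plus bound fraction make one, and the bound fraction, the catalyst intermediate, is fed by capture of open intermediate and drained by two exits, which I reckon per catalyst intermediate, with partner taken as charged:

forward exit, with partner = 135 h⁻¹

back exit, to free catalyst and open intermediate = 167 h⁻¹

forward / (forward + back) = 44.7%

This share, the commitment, is the part of the catalyst intermediate that leaves towards target. The two exits together, divided by the capture constant, give the fraction of the substrate charge in open intermediate at which bound and free catalyst stand equal: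

even level = 79.4%

The open intermediate can't exceed the 20% converted, which is below that level, so with the exits as reckoned I expect free catalyst as the resting state in this flask, with an estimated 79.9% of the charge or more. With open intermediate held fixed, more partner raises the rate directly but thins the bound fraction through the commitment:

order in partner = 1 − free share × commitment

That runs from 0.553 at a free share of one to 0.643 at the estimated free share. My reckoning stops here, short of the order in free catalyst.

The forecast says free catalyst at 88.5%, orders of 0.58 in partner and 1.38 in free catalyst, and a factor of 2.47, with the partner order below 1 because “the catalyst intermediate partly reverts rather than going on to target”.

The flask gives free catalyst at 88.6%, orders of 0.59 and 1.4, and a factor of 2.40; that free share and the commitment give 0.604 for the partner order. A simulated run of this flask without the back exit, so with a commitment of one, shows the weight of that step: the order in partner falls to 0.27.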